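**Retrosynthetic overview**

1. Locants: C1 benzylic CH2; C2–C7 cyclohexane (C3 exo-methylene carbon, C6 CHBr, C7 quaternary C–CH3); C8–C13 chain (C10 CHBr, C11 tertiary carbinol); C14 lactone carbinol. The strategy rests on C10, C11 and the C11 methyl: a propene unit between the CH2 groups C9 and C12, whose anti Br/OH pair is stored as the (E)-C10=C11 alkene.
2. Key disconnections: C9–C10 and C11–C12 (one-pot double sp3–sp2 Negishi coupling on (E)-2-bromo-1-iodopropene), then the C10–Br/C11–OH pair (epoxide opened by bromide) and the O–C14 ester bond.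
3. Ring fragment from cyclohexane-1,3-dione: C7 and the C6 carbinol by CBS desymmetrisation, C6–Br by inversion, the C1–C2 bond by Negishi coupling of an enol triflate, C2–H by hydroboration, C3=CH2 by methylenation.
4. Tail fragment: acetate aldol of methacrolein sets C14; both fragments enter the coupling as primary alkylzinc iodides.
5. Ring order: the cyclohexane and the arene come from the starting materials; the only ring closed is the 15-membered lactone, formed after the bromohydrin has been set on the open chain.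

Key step: step 22

Remark on the chemistry: the target is 2R,6S,7S,10R,11S,14S in these locants. The phenol is carried as a MOM ether and the acid as a methyl ester. C14–O stays silylated until the epoxide has been opened, because a free C14–OH four atoms from the C10–C11 epoxide would cyclise to a tetrahydrofuran.
Assumption: 2-[(tert-butyldiphenylsilyl)oxy]acetaldehyde, (S)-HYTRA and the L-fructose-type (ent) Shi ketone are treated as purchasable.

**Aryl fragment**

Step 1
Reactants: 1 methyl 3-formyl-4-hydroxybenzoate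
Product: 2 methyl 3-formyl-4-(methoxymethoxy)benzoate
Conditions: MOMCl, i-Pr2NEt, CH2Cl2, 0 → 23 °C
Reagents that add atoms: chloromethyl methyl ether (MOMCl), COCCl
Why: O-alkylation of the phenol (Williamson type) gives an acetal that should survive the enolate, organozinc, borane, fluoride and hydroxide steps and leave under mild acid at the end.

Step 2
Reactants: 2 methyl 3-formyl-4-(methoxymethoxy)benzoate
Product: 3 methyl 3-(hydroxymethyl)-4-(methoxymethoxy)benzoate
Conditions: NaBH4, MeOH, 0 °C
Reagents that add atoms: none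
Why: Borohydride reduction is chemoselective for the aldehyde over the aryl methyl ester.

Step 3
Reactants: 3 methyl 3-(hydroxymethyl)-4-(methoxymethoxy)benzoate
Product: 4 methyl 3-(bromomethyl)-4-(methoxymethoxy)benzoate
Conditions: CBr4, PPh3, CH2Cl2, 0 °C
Reagents that add atoms: carbon tetrabromide, BrC(Br)(Br)Br
Why: Appel bromination of a primary benzylic alcohol runs under neutral conditions that keep the MOM acetal.

**Ring fragment**

Step 4
Reactants: 5 cyclohexane-1,3-dione; 6 2-[(tert-butyldiphenylsilyl)oxy]acetaldehyde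
Product: 8 2-{2-[(tert-butyldiphenylsilyl)oxy]ethyl}cyclohexane-1,3-dione, via alkylidene dione 7 (not isolated)
Conditions: Hantzsch ester (1.0 equiv), L-proline (10 mol%), CH2Cl2, 23 °C
Reagents that add atoms: none
Why: In this organocatalytic reductive alkylation a Knoevenagel condensation gives the alkylidene dione, which the Hantzsch ester reduces by conjugate hydride transfer, so the dione carbon receives the two-carbon C8–C9 arm without O-alkylation.

Step 5
Reactants: 8 2-{2-[(tert-butyldiphenylsilyl)oxy]ethyl}cyclohexane-1,3-dione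
Product: 9 2-{2-[(tert-butyldiphenylsilyl)oxy]ethyl}-2-methylcyclohexane-1,3-dione
Conditions: MeI, K2CO3, acetone, 56 °C
Reagents that add atoms: iodomethane, CI
Why: C-Alkylation of the stabilised dione enolate creates the prochiral quaternary carbon (future C7); the O-methyl enol ether expected alongside is separable and can be hydrolysed back to 8.

Step 6
Reactants: 9 2-{2-[(tert-butyldiphenylsilyl)oxy]ethyl}-2-methylcyclohexane-1,3-dione
Product: 10 (2R,3R)-2-{2-[(tert-butyldiphenylsilyl)oxy]ethyl}-3-hydroxy-2-methylcyclohexan-1-one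
Conditions: (S)-2-methyl-CBS-oxazaborolidine (20 mol%), catecholborane (1.2 equiv), toluene, −78 → −40 °C; MeOH, aqueous work-up
Reagents that add atoms: none
Why: The Corey–Bakshi–Shibata reduction acts as a desymmetrisation: with the quaternary carbon as the large group the (S)-catalyst should give the 3R carbinol, and hydride should enter anti to the larger silyloxyethyl arm, so OH ends cis to that arm and C7 and the C6 carbinol are fixed together.

Step 7
Reactants: 10 (2R,3R)-2-{2-[(tert-butyldiphenylsilyl)oxy]ethyl}-3-hydroxy-2-methylcyclohexan-1-one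
Product: 11 (2S,3S)-3-bromo-2-{2-[(tert-butyldiphenylsilyl)oxy]ethyl}-2-methylcyclohexan-1-one
Conditions: PPh3, CBr4, 2,6-lutidine, CH2Cl2 then toluene, 0 → 40 °C
Reagents that add atoms: carbon tetrabromide, BrC(Br)(Br)Br
Why: In this Appel reaction bromide displaces the alkoxyphosphonium group by SN2 with inversion, turning the C6–OH cis to the C8 arm into the C6–Br trans to it (6S); the flanking ketone disfavours ionisation and 1,2-shifts from C7, the arm is syn to the leaving group and cannot participate, and E2 toward C5 is the competing path.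

Step 8
Reactants: 11 (2S,3S)-3-bromo-2-{2-[(tert-butyldiphenylsilyl)oxy]ethyl}-2-methylcyclohexan-1-one
Product: 12 (5S,6S)-5-bromo-6-{2-[(tert-butyldiphenylsilyl)oxy]ethyl}-6-methylcyclohex-1-en-1-yl trifluoromethanesulfonate
Conditions: KHMDS, THF, −78 °C; PhNTf2, −78 → 0 °C
Reagents that add atoms: N-phenylbis(trifluoromethanesulfonimide), O=S(=O)(N(c1ccccc1)S(=O)(=O)C(F)(F)F)C(F)(F)F
Why: Enolate O-triflation is regiodefined because only C3 carries enolisable hydrogens, and the equatorial bromide has no antiperiplanar hydrogen for E2.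

Step 9
Reactants: 12 (5S,6S)-5-bromo-6-{2-[(tert-butyldiphenylsilyl)oxy]ethyl}-6-methylcyclohex-1-en-1-yl trifluoromethanesulfonate; 4 methyl 3-(bromomethyl)-4-(methoxymethoxy)benzoate
Product: 14 methyl 3-{[(5S,6S)-5-bromo-6-{2-[(tert-butyldiphenylsilyl)oxy]ethyl}-6-methylcyclohex-1-en-1-yl]methyl}-4-(methoxymethoxy)benzoate, via benzylzinc bromide 13 (not isolated)
Conditions: 4, Zn dust, LiCl, THF, 0 → 23 °C; then 12, Pd(OAc)2/SPhos (5 mol%), THF, 50 °C
Reagents that add atoms: none
Why: In this Negishi sp3–sp2 coupling zinc inserts into the benzylic C–Br bond and Pd(0) adds to the alkenyl triflate far faster than to the unactivated secondary alkyl bromide, so C1–C2 forms with ester, acetal and silyl ether untouched.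

Step 10
Reactants: 14 methyl 3-{[(5S,6S)-5-bromo-6-{2-[(tert-butyldiphenylsilyl)oxy]ethyl}-6-methylcyclohex-1-en-1-yl]methyl}-4-(methoxymethoxy)benzoate
Product: 16 methyl 3-{[(1S,2S,3S,6S)-3-bromo-2-{2-[(tert-butyldiphenylsilyl)oxy]ethyl}-6-hydroxy-2-methylcyclohexyl]methyl}-4-(methoxymethoxy)benzoate, via C3 alkylborane 15 (not isolated)
Conditions: BH3·THF, THF, 0 → 23 °C; then aq. NaOAc, 30% H2O2, 0 → 23 °C
Reagents that add atoms: hydrogen peroxide, OO
Why: In this hydroboration–oxidation boron adds to the less substituted C3 and hydrogen to C2 (syn), expected from the face opposite the pseudoaxial C7 methyl in the half-chair with C6–Br equatorial, which places C2–H cis to the C8 arm and the benzyl group trans to it (2R in the target); BH3 is slow toward the aryl ester and the buffered peroxide spares it.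

Step 11
Reactants: 16 methyl 3-{[(1S,2S,3S,6S)-3-bromo-2-{2-[(tert-butyldiphenylsilyl)oxy]ethyl}-6-hydroxy-2-methylcyclohexyl]methyl}-4-(methoxymethoxy)benzoate
Product: 17 methyl 3-{[(1S,2S,3S)-3-bromo-2-{2-[(tert-butyldiphenylsilyl)oxy]ethyl}-2-methyl-6-oxocyclohexyl]methyl}-4-(methoxymethoxy)benzoate
Conditions: Dess–Martin periodinane, NaHCO3, CH2Cl2, 23 °C
Reagents that add atoms: none
Why: Dess–Martin oxidation gives the C3 ketone under buffered conditions that should not epimerise C2; any C2 epimer carried over from step 10 is separable here and can be recycled by brief DBU equilibration.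

Step 12
Reactants: 17 methyl 3-{[(1S,2S,3S)-3-bromo-2-{2-[(tert-butyldiphenylsilyl)oxy]ethyl}-2-methyl-6-oxocyclohexyl]methyl}-4-(methoxymethoxy)benzoate
Product: 18 methyl 3-{[(1R,2S,3S)-3-bromo-2-{2-[(tert-butyldiphenylsilyl)oxy]ethyl}-2-methyl-6-methylidenecyclohexyl]methyl}-4-(methoxymethoxy)benzoate
Conditions: Zn, CH2Br2, TiCl4, THF/CH2Cl2, 0 → 23 °C
Reagents that add atoms: dibromomethane, BrCBr
Why: The non-basic Takai–Lombardo reagent methylenates hindered, enolisable ketones without epimerising the α-centre and is selective for ketones over esters.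

Step 13
Reactants: 18 methyl 3-{[(1R,2S,3S)-3-bromo-2-{2-[(tert-butyldiphenylsilyl)oxy]ethyl}-2-methyl-6-methylidenecyclohexyl]methyl}-4-(methoxymethoxy)benzoate
Product: 19 methyl 3-{[(1R,2S,3S)-3-bromo-2-(2-hydroxyethyl)-2-methyl-6-methylidenecyclohexyl]methyl}-4-(methoxymethoxy)benzoate
Conditions: HF·pyridine, pyridine, THF, 0 → 23 °C
Reagents that add atoms: none
Why: Buffered acidic fluoride cleaves the silyl ether; a basic fluoride source is avoided so that the freed C9 oxygen cannot displace the C6 bromide intramolecularly.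

Step 14
Reactants: 19 methyl 3-{[(1R,2S,3S)-3-bromo-2-(2-hydroxyethyl)-2-methyl-6-methylidenecyclohexyl]methyl}-4-(methoxymethoxy)benzoate
Product: 20 methyl 3-{[(1R,2S,3S)-3-bromo-2-(2-iodoethyl)-2-methyl-6-methylidenecyclohexyl]methyl}-4-(methoxymethoxy)benzoate
Conditions: I2, PPh3, imidazole, CH2Cl2, 0 °C
Reagents that add atoms: iodine, II
Why: Appel-type iodination converts the primary alcohol via its alkoxyphosphonium salt, while the hindered secondary bromide does not exchange.

Step 15
Reactants: 20 methyl 3-{[(1R,2S,3S)-3-bromo-2-(2-iodoethyl)-2-methyl-6-methylidenecyclohexyl]methyl}-4-(methoxymethoxy)benzoate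
Product: 21 ring alkylzinc iodide, methyl 3-{[(1R,2S,3S)-3-bromo-2-[2-(iodozincio)ethyl]-2-methyl-6-methylidenecyclohexyl]methyl}-4-(methoxymethoxy)benzoate (THF solution, titrated and used directly)
Conditions: Zn dust (activated with BrCH2CH2Br and TMSCl), LiCl, THF, 30 °C
Reagents that add atoms: zinc, [Zn]
Why: LiCl-mediated zinc insertion takes the primary C–I bond near room temperature, where the neopentyl-type secondary bromide, the ester and the acetal are inert.

**Linchpin**

Step 16
Reactants: 22 propyne
Product: 23 (E)-2-bromo-1-iodoprop-1-ene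
Conditions: IBr, CH2Cl2, −78 → 0 °C, dark
Reagents that add atoms: iodine monobromide, IBr
Why: Electrophilic anti addition places iodine on the terminal carbon and bromide opens the iodonium ion at the methyl-bearing carbon from the opposite side, giving the E isomer.

**Tail fragment**

Step 17
Reactants: 24 methacrolein; 25 (S)-2-hydroxy-1,2,2-triphenylethyl acetate ((S)-HYTRA)
Product: 26 (S)-2-hydroxy-1,2,2-triphenylethyl (S)-3-hydroxy-4-methylpent-4-enoate
Conditions: 25, LDA (2.1 equiv), THF, −78 → 0 °C; then 24, −110 °C; aq. NH4Cl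
Reagents that add atoms: none
Why: In this auxiliary-controlled acetate aldol the HYTRA dianion adds 1,2 to the enal with the facial bias of the auxiliary, whose (S)-form gives the (S)-carbinol when the aldehyde substituent outranks CH2CO2R, setting C14; the minor diastereomer should be removable by crystallisation.

Step 18
Reactants: 26 (S)-2-hydroxy-1,2,2-triphenylethyl (S)-3-hydroxy-4-methylpent-4-enoate
Product: 27 (S)-2-hydroxy-1,2,2-triphenylethyl (S)-3-[(tert-butyldimethylsilyl)oxy]-4-methylpent-4-enoate
Conditions: TBSCl, imidazole, DMF, 23 → 40 °C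
Reagents that add atoms: tert-butyldimethylsilyl chloride, CC(C)(C)[Si](C)(C)Cl
Why: Silylation takes the secondary allylic alcohol, while the tertiary diphenylcarbinol of the auxiliary is too hindered to react.

Step 19
Reactants: 27 (S)-2-hydroxy-1,2,2-triphenylethyl (S)-3-[(tert-butyldimethylsilyl)oxy]-4-methylpent-4-enoate
Product: 28 (S)-3-[(tert-butyldimethylsilyl)oxy]-4-methylpent-4-en-1-ol
Conditions: DIBAL-H (4 equiv), CH2Cl2, −78 → 0 °C; Rochelle salt
Reagents that add atoms: none
Why: Hydride reduction cleaves the auxiliary ester to the primary alcohol (C12) and releases the triphenylethanediol for recovery.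

Step 20
Reactants: 28 (S)-3-[(tert-butyldimethylsilyl)oxy]-4-methylpent-4-en-1-ol
Product: 29 (S)-tert-butyl[(5-iodo-2-methylpent-1-en-3-yl)oxy]dimethylsilane
Conditions: I2, PPh3, imidazole, CH2Cl2, 0 °C
Reagents that add atoms: iodine, II
Why: Appel-type iodination of the primary alcohol leaves the allylic silyl ether and the 1,1-disubstituted alkene alone.

Step 21
Reactants: 29 (S)-tert-butyl[(5-iodo-2-methylpent-1-en-3-yl)oxy]dimethylsilane
Product: 30 tail alkylzinc iodide, (S)-{3-[(tert-butyldimethylsilyl)oxy]-4-methylpent-4-en-1-yl}zinc iodide (THF solution, titrated and used directly)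
Conditions: Zn dust (activated), LiCl, THF, 30 °C
Reagents that add atoms: zinc, [Zn]
Why: Zinc insertion into the primary iodide gives a reagent whose γ-silyloxy group is too poor a leaving group for 1,3-elimination.

**Assembly**

Step 22
Reactants: 21 ring alkylzinc iodide; 23 (E)-2-bromo-1-iodoprop-1-ene; 30 tail alkylzinc iodide
Product: 32 seco ester, methyl 3-{[(1R,2S,3S)-3-bromo-2-[(3E,7S)-7-[(tert-butyldimethylsilyl)oxy]-4,8-dimethylnona-3,8-dien-1-yl]-2-methyl-6-methylidenecyclohexyl]methyl}-4-(methoxymethoxy)benzoate, via ring-linchpin bromoalkene 31 (not isolated)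
Conditions: 21 (1.0 equiv), 23 (1.15 equiv), PdCl2(DPEphos) (5 mol%), THF, 0 → 23 °C; then 30 (2 equiv), Pd(t-Bu3P)2 (5 mol%), THF, 23 → 50 °C
Reagents that add atoms: none
Why: Pd(0) inserts into the C–I bond of 23, which is far more reactive than the C–Br bond on the methyl-bearing carbon; the primary alkylzinc 21 transmetalates and reductive elimination forms C9–C10 to give bromoalkene 31, and a second cycle at the slower alkenyl bromide, driven by the bulky electron-rich phosphine and excess 30, forms C11–C12. The closest known reaction type is the stepwise Negishi coupling of alkylzinc halides with (E)-1-bromo-2-iodoalkenes and related dihaloalkenes, which runs with retention of alkene geometry. No ring is closed and no stereocentre is created: three finished fragments are joined, and the E geometry delivered by 23 is the stored form of the anti C10/C11 relationship. The step needs site selectivity (ring on C10, tail on C11), secured by the C–I/C–Br rate gap and by having no free 21 left when 30 is added, and chemoselectivity over the secondary C6–Br bond, secured because unactivated neopentyl-type alkyl bromides do not add to these palladium catalysts or to zinc at 50 °C or below. Chelating and bulky phosphines keep β-hydride elimination of the alkylpalladium intermediates slower than reductive elimination, and fast transmetalation limits loss of the linchpin by β-bromide elimination to propyne.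

**Endgame**

Step 23
Reactants: 32 seco ester
Product: 33 epoxy ester, the (10S,11S)-10,11-epoxide of 32
Conditions: ent-Shi ketone (30 mol%), Oxone, K2CO3, Bu4NHSO4, MeCN/dimethoxymethane/aq. borate–EDTA buffer, 0 °C
Reagents that add atoms: potassium peroxymonosulfate (Oxone), [K+].[O-]S(=O)(=O)OO
Why: In this Shi epoxidation the dioxirane of the L-fructose-type ketone attacks the trisubstituted (E)-alkene through the spiro transition state on the face opposite to that taken by the D-fructose ketone (which gives R,R epoxides), so the 10S,11S epoxide should form under reagent control, and the two 1,1-disubstituted alkenes are poor substrates for this catalyst.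

Step 24
Reactants: 33 epoxy ester
Product: 34 epoxy acid, the free benzoic acid of 33 (C14–OTBS retained)
Conditions: LiOH·H2O, THF/MeOH/H2O, 45 °C; then 10% citric acid to pH 5, 0 °C
Reagents that add atoms: lithium hydroxide, [Li+].[OH-]
Why: Saponification of the methyl benzoate is compatible with the epoxide, the equatorial neopentyl bromide, the MOM acetal and the secondary silyl ether, and keeping C14–O silylated means no 4,5-epoxy alcohol is ever present.

Step 25
Reactants: 34 epoxy acid
Product: 35 bromohydrin acid, (10R)-bromo-(11S)-hydroxy seco acid with C14–OTBS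
Conditions: Li2NiBr4, THF, 0 → 23 °C
Reagents that add atoms: dilithium tetrabromonickelate(II), [Li+].[Li+].Br[Ni-2](Br)(Br)Br
Why: The soft bromide of Li2NiBr4 opens the trisubstituted epoxide by SN2 at the less substituted C10 with inversion (10S epoxide carbon to 10R bromide) and leaves the C11–O bond intact (11S tertiary alcohol), giving the anti bromohydrin encoded by the E alkene.

Step 26
Reactants: 35 bromohydrin acid
Product: 36 seco acid with free C14–OH, (10R)-bromo-(11S),(14S)-dihydroxy acid
Conditions: HF·pyridine, pyridine, THF, 0 → 23 °C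
Reagents that add atoms: none
Why: Acidic fluoride cleaves the allylic TBS ether; basic fluoride is avoided because alkoxide formation would re-close the bromohydrin to the epoxide.

Step 27
Reactants: 36 seco acid with free C14–OH
Product: 37 O-(methoxymethyl)bromophycolide E
Conditions: 2-methyl-6-nitrobenzoic anhydride (MNBA), DMAP, CH2Cl2 (1 mM, slow addition), 23 °C
Reagents that add atoms: none
Why: In this Shiina macrolactonisation the mixed anhydride is attacked via its acyl-DMAP form by the secondary C14–OH under high dilution, closing the 15-membered lactone with retention at C14; the tertiary C11–OH and the protected phenol cannot compete.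

Step 28
Reactants: 37 O-(methoxymethyl)bromophycolide E
Product: 38 bromophycolide E
Conditions: NaHSO4·SiO2, CH2Cl2, 23 °C
Reagents that add atoms: none
Why: Acid-catalysed acetal hydrolysis on a mild solid acid is selective for phenolic MOM ethers and should spare the bromohydrin, the allylic ester and both 1,1-disubstituted alkenes.

**Compound list**

1 | methyl 3-formyl-4-hydroxybenzoate | COC(=O)c1ccc(O)c(C=O)c1 | starting material
2 | methyl 3-formyl-4-(methoxymethoxy)benzoate | COC(=O)c1ccc(OCOC)c(C=O)c1 | intermediate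
3 | methyl 3-(hydroxymethyl)-4-(methoxymethoxy)benzoate | COC(=O)c1ccc(OCOC)c(CO)c1 | intermediate
4 | methyl 3-(bromomethyl)-4-(methoxymethoxy)benzoate | COC(=O)c1ccc(OCOC)c(CBr)c1 | intermediate
5 | cyclohexane-1,3-dione | O=C1CCCC(=O)C1 | starting material
6 | 2-[(tert-butyldiphenylsilyl)oxy]acetaldehyde | CC(C)(C)[Si](c1ccccc1)(c1ccccc1)OCC=O | starting material
7 | 2-{2-[(tert-butyldiphenylsilyl)oxy]ethylidene}cyclohexane-1,3-dione | CC(C)(C)[Si](c1ccccc1)(c1ccccc1)OCC=C2C(=O)CCCC2=O | intermediate
8 | 2-{2-[(tert-butyldiphenylsilyl)oxy]ethyl}cyclohexane-1,3-dione | CC(C)(C)[Si](c1ccccc1)(c1ccccc1)OCCC2C(=O)CCCC2=O | intermediate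
9 | 2-{2-[(tert-butyldiphenylsilyl)oxy]ethyl}-2-methylcyclohexane-1,3-dione | CC(C)(C)[Si](c1ccccc1)(c1ccccc1)OCCC2(C)C(=O)CCCC2=O | intermediate
10 | (2R,3R)-2-{2-[(tert-butyldiphenylsilyl)oxy]ethyl}-3-hydroxy-2-methylcyclohexan-1-one | CC(C)(C)[Si](c1ccccc1)(c1ccccc1)OCC[C@@]2(C)C(=O)CCC[C@H]2O | intermediate
11 | (2S,3S)-3-bromo-2-{2-[(tert-butyldiphenylsilyl)oxy]ethyl}-2-methylcyclohexan-1-one | CC(C)(C)[Si](c1ccccc1)(c1ccccc1)OCC[C@@]2(C)C(=O)CCC[C@@H]2Br | intermediate
12 | (5S,6S)-5-bromo-6-{2-[(tert-butyldiphenylsilyl)oxy]ethyl}-6-methylcyclohex-1-en-1-yl trifluoromethanesulfonate | CC(C)(C)[Si](c1ccccc1)(c1ccccc1)OCC[C@@]2(C)C(OS(=O)(=O)C(F)(F)F)=CCC[C@@H]2Br | intermediate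
13 | {[5-(methoxycarbonyl)-2-(methoxymethoxy)phenyl]methyl}zinc bromide | COC(=O)c1ccc(OCOC)c(C[Zn]Br)c1 | intermediate
14 | methyl 3-{[(5S,6S)-5-bromo-6-{2-[(tert-butyldiphenylsilyl)oxy]ethyl}-6-methylcyclohex-1-en-1-yl]methyl}-4-(methoxymethoxy)benzoate | CC(C)(C)[Si](c1ccccc1)(c1ccccc1)OCC[C@@]2(C)C(Cc3cc(ccc3OCOC)C(=O)OC)=CCC[C@@H]2Br | intermediate
15 | C3 monoalkylborane from 14 (boron on C3, syn to the new C2–H) | CC(C)(C)[Si](c1ccccc1)(c1ccccc1)OCC[C@@]2(C)[C@H](Cc3cc(ccc3OCOC)C(=O)OC)[C@@H](B)CC[C@@H]2Br | intermediate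
16 | methyl 3-{[(1S,2S,3S,6S)-3-bromo-2-{2-[(tert-butyldiphenylsilyl)oxy]ethyl}-6-hydroxy-2-methylcyclohexyl]methyl}-4-(methoxymethoxy)benzoate | CC(C)(C)[Si](c1ccccc1)(c1ccccc1)OCC[C@@]2(C)[C@H](Cc3cc(ccc3OCOC)C(=O)OC)[C@@H](O)CC[C@@H]2Br | intermediate
17 | methyl 3-{[(1S,2S,3S)-3-bromo-2-{2-[(tert-butyldiphenylsilyl)oxy]ethyl}-2-methyl-6-oxocyclohexyl]methyl}-4-(methoxymethoxy)benzoate | CC(C)(C)[Si](c1ccccc1)(c1ccccc1)OCC[C@@]2(C)[C@H](Cc3cc(ccc3OCOC)C(=O)OC)C(=O)CC[C@@H]2Br | intermediate
18 | methyl 3-{[(1R,2S,3S)-3-bromo-2-{2-[(tert-butyldiphenylsilyl)oxy]ethyl}-2-methyl-6-methylidenecyclohexyl]methyl}-4-(methoxymethoxy)benzoate | CC(C)(C)[Si](c1ccccc1)(c1ccccc1)OCC[C@@]2(C)[C@H](Cc3cc(ccc3OCOC)C(=O)OC)C(=C)CC[C@@H]2Br | intermediate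
19 | methyl 3-{[(1R,2S,3S)-3-bromo-2-(2-hydroxyethyl)-2-methyl-6-methylidenecyclohexyl]methyl}-4-(methoxymethoxy)benzoate | OCC[C@@]1(C)[C@H](Cc2cc(ccc2OCOC)C(=O)OC)C(=C)CC[C@@H]1Br | intermediate
20 | methyl 3-{[(1R,2S,3S)-3-bromo-2-(2-iodoethyl)-2-methyl-6-methylidenecyclohexyl]methyl}-4-(methoxymethoxy)benzoate | ICC[C@@]1(C)[C@H](Cc2cc(ccc2OCOC)C(=O)OC)C(=C)CC[C@@H]1Br | intermediate
21 | ring alkylzinc iodide (zinc on C9) | I[Zn]CC[C@@]1(C)[C@H](Cc2cc(ccc2OCOC)C(=O)OC)C(=C)CC[C@@H]1Br | intermediate
22 | propyne | CC#C | starting material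
23 | (E)-2-bromo-1-iodoprop-1-ene | Br/C(C)=C/I | intermediate
24 | methacrolein | CC(=C)C=O | starting material
25 | (S)-2-hydroxy-1,2,2-triphenylethyl acetate ((S)-HYTRA) | CC(=O)O[C@@H](c1ccccc1)C(O)(c1ccccc1)c1ccccc1 | starting material
26 | (S)-2-hydroxy-1,2,2-triphenylethyl (S)-3-hydroxy-4-methylpent-4-enoate | C=C(C)[C@@H](O)CC(=O)O[C@@H](c1ccccc1)C(O)(c1ccccc1)c1ccccc1 | intermediate
27 | (S)-2-hydroxy-1,2,2-triphenylethyl (S)-3-[(tert-butyldimethylsilyl)oxy]-4-methylpent-4-enoate | C=C(C)[C@@H](O[Si](C)(C)C(C)(C)C)CC(=O)O[C@@H](c1ccccc1)C(O)(c1ccccc1)c1ccccc1 | intermediate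
28 | (S)-3-[(tert-butyldimethylsilyl)oxy]-4-methylpent-4-en-1-ol | C=C(C)[C@@H](O[Si](C)(C)C(C)(C)C)CCO | intermediate
29 | (S)-tert-butyl[(5-iodo-2-methylpent-1-en-3-yl)oxy]dimethylsilane | C=C(C)[C@@H](O[Si](C)(C)C(C)(C)C)CCI | intermediate
30 | tail alkylzinc iodide (zinc on C12) | C=C(C)[C@@H](O[Si](C)(C)C(C)(C)C)CC[Zn]I | intermediate
31 | ring-linchpin (E)-bromoalkene (C9–C10 formed, Br on C11) | Br/C(C)=C/CC[C@@]1(C)[C@H](Cc2cc(ccc2OCOC)C(=O)OC)C(=C)CC[C@@H]1Br | intermediate
32 | seco ester with (E)-C10=C11 alkene | C=C(C)[C@@H](O[Si](C)(C)C(C)(C)C)CC/C(C)=C/CC[C@@]1(C)[C@H](Cc2cc(ccc2OCOC)C(=O)OC)C(=C)CC[C@@H]1Br | intermediate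
33 | (10S,11S)-epoxy ester | C=C(C)[C@@H](O[Si](C)(C)C(C)(C)C)CC[C@]1(C)O[C@H]1CC[C@@]2(C)[C@H](Cc3cc(ccc3OCOC)C(=O)OC)C(=C)CC[C@@H]2Br | intermediate
34 | (10S,11S)-epoxy acid | C=C(C)[C@@H](O[Si](C)(C)C(C)(C)C)CC[C@]1(C)O[C@H]1CC[C@@]2(C)[C@H](Cc3cc(ccc3OCOC)C(=O)O)C(=C)CC[C@@H]2Br | intermediate
35 | bromohydrin acid (10R-Br, 11S-OH, C14–OTBS) | C=C(C)[C@@H](O[Si](C)(C)C(C)(C)C)CC[C@](C)(O)[C@H](Br)CC[C@@]1(C)[C@H](Cc2cc(ccc2OCOC)C(=O)O)C(=C)CC[C@@H]1Br | intermediate
36 | seco acid (10R-Br, 11S-OH, 14S-OH) | C=C(C)[C@@H](O)CC[C@](C)(O)[C@H](Br)CC[C@@]1(C)[C@H](Cc2cc(ccc2OCOC)C(=O)O)C(=C)CC[C@@H]1Br | intermediate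
37 | O-(methoxymethyl)bromophycolide E | C=C(C)[C@@H]1CC[C@](C)(O)[C@H](Br)CC[C@@]2(C)[C@H](Cc3cc(ccc3OCOC)C(=O)O1)C(=C)CC[C@@H]2Br | intermediate
38 | bromophycolide E | C=C(C)[C@@H]1CC[C@](C)(O)[C@H](Br)CC[C@@]2(C)[C@H](Cc3cc(ccc3O)C(=O)O1)C(=C)CC[C@@H]2Br | target

**Step count**

Total step count: 28. Longest linear sequence: 19 steps (steps 4–15 and 22–28, from 5 and 6).

**Steps most likely to fail**

Step 22. The alkenylpalladium formed at C–I may lose bromide from the neighbouring carbon (β-bromide elimination to propyne) before transmetalation. The ring zinc reagent may also couple at both halogens, and the slow second coupling may erode the E geometry. The fallback sets out from 29 and 21 and comes back at 32. Iodide 29 is alkylated with lithium acetylide–ethylenediamine in DMSO to give the terminal alkyne (S)-tert-butyldimethyl[(2-methylhept-1-en-6-yn-3-yl)oxy]silane F1. Zirconium-catalysed methylalumination (Me3Al, Cp2ZrCl2, CH2Cl2) adds methyl and aluminium syn across the alkyne to give the (E)-alkenyl(dimethyl)alane F2. Iodinolysis then gives (S,E)-tert-butyl[(7-iodo-2,6-dimethylhepta-1,6-dien-3-yl)oxy]dimethylsilane F3. A single palladium-catalysed sp3–sp2 Negishi coupling of F3 with 21 forms C9–C10 and gives 32. The trisubstituted alkene is then built by carbometalation, and no 1,2-dihaloalkene is exposed to palladium.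

Step 7. Substitution at the neopentyl-type carbinol may be too slow, so that elimination toward C5 or ionisation with loss of configuration takes over. The fallback sets out from 10 and comes back at 11. Activation and displacement are separated: Tf2O and pyridine in CH2Cl2 at −40 °C give the isolable triflate (1R,2R)-2-{2-[(tert-butyldiphenylsilyl)oxy]ethyl}-2-methyl-3-oxocyclohexyl trifluoromethanesulfonate F4. Tetrabutylammonium bromide in toluene at −20 → 20 °C then displaces the triflate with inversion to give 11. The much better leaving group and the phosphine-free, unsolvated bromide should let SN2 run well below the temperature at which E2 sets in.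

Step 6. The catalyst may discriminate poorly between the two carbonyl groups or between their faces on the flexible six-membered dione (low cis/trans ratio or low enantiomeric purity). The fallback sets out from 9 and comes back at 10. Sub-stoichiometric NaBH4 in MeOH/CH2Cl2 at −78 °C reduces 9, with hydride anti to the larger arm, to the racemic cis ketol: 10 together with its enantiomer (2S,3S)-2-{2-[(tert-butyldiphenylsilyl)oxy]ethyl}-3-hydroxy-2-methylcyclohexan-1-one F5. Lipase-catalysed transesterification (Burkholderia cepacia lipase, vinyl acetate, MTBE) is expected, by the empirical rule for secondary alcohols, to acylate the 3R alcohol to (1R,2R)-2-{2-[(tert-butyldiphenylsilyl)oxy]ethyl}-2-methyl-3-oxocyclohexyl acetate F6. F6 is separated from F5 and methanolysed (K2CO3, MeOH) to 10. Enantiopurity then comes from an enzymatic resolution and not from the reduction.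

**Further compounds**

F1 | step 22 | (S)-tert-butyldimethyl[(2-methylhept-1-en-6-yn-3-yl)oxy]silane | C=C(C)[C@@H](O[Si](C)(C)C(C)(C)C)CCC#C
F2 | step 22 | (E)-alkenyl(dimethyl)alane from methylalumination of F1 | C=C(C)[C@@H](O[Si](C)(C)C(C)(C)C)CC/C(C)=C/[Al](C)C
F3 | step 22 | (S,E)-tert-butyl[(7-iodo-2,6-dimethylhepta-1,6-dien-3-yl)oxy]dimethylsilane | C=C(C)[C@@H](O[Si](C)(C)C(C)(C)C)CC/C(C)=C/I
F4 | step 7 | (1R,2R)-2-{2-[(tert-butyldiphenylsilyl)oxy]ethyl}-2-methyl-3-oxocyclohexyl trifluoromethanesulfonate | CC(C)(C)[Si](c1ccccc1)(c1ccccc1)OCC[C@@]2(C)C(=O)CCC[C@H]2OS(=O)(=O)C(F)(F)F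
F5 | step 6 | (2S,3S)-2-{2-[(tert-butyldiphenylsilyl)oxy]ethyl}-3-hydroxy-2-methylcyclohexan-1-one | CC(C)(C)[Si](c1ccccc1)(c1ccccc1)OCC[C@]2(C)C(=O)CCC[C@@H]2O
F6 | step 6 | (1R,2R)-2-{2-[(tert-butyldiphenylsilyl)oxy]ethyl}-2-methyl-3-oxocyclohexyl acetate | CC(C)(C)[Si](c1ccccc1)(c1ccccc1)OCC[C@@]2(C)C(=O)CCC[C@H]2OC(C)=O
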